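**Retrosynthetic overview**
1. Target 22 ⇐ penta-MOM ether 21 by global acetal hydrolysis (last step).
2. 21 ⇐ dihydrobenzofuran acid 20 + lactate acrylate 8: the C4–vinyl bond comes from a carboxylate-directed ortho C–H olefination.
3. 20 ⇐ aryl diazoacetate 18 (from tosylhydrazone 17): the C2–C3 bond is closed by an enantioselective cobalt metalloradical 1,5-HAT/radical substitution. This forms the only ring made in the synthesis, the dihydrofuran ring, on a catechol-derived benzene ring.
4. 17 ⇐ aryl glyoxylate 15 (ortho-lithiation of bis-MOM catechol, dimethyl oxalate, selective unmasking) + benzylic alcohol 11 (Mitsunobu ether).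
5. 8 and 11 ⇐ aryl bromide 3, through Grignard reagent 5 with methyl (R)-glycidate and through aryllithium 10 with formaldehyde; all three benzene rings come from catechol.

Assumption: the identifier is taken to mean exactly the given SMILES, i.e. the 9''-methyl ester of (+)-lithospermic acid (2S,3S in the dihydrobenzofuran, R in the lactate, E alkene).

**Route**

Step 1
Reactants: 1 catechol (benzene-1,2-diol)
Product: 2 1,2-bis(methoxymethoxy)benzene
Conditions: MOMCl (2.5 eq), i-Pr2NEt (3 eq), CH2Cl2, 0 °C → rt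
Reagents that add atoms: chloromethyl methyl ether (MOMCl), COCCl
Why: Williamson-type O-alkylation of both phenols gives the bis-acetal, which is stable to organometallics and base and later directs ortho-lithiation.

Step 2
Reactants: 2 1,2-bis(methoxymethoxy)benzene
Product: 3 4-bromo-1,2-bis(methoxymethoxy)benzene
Conditions: NBS (1.05 eq), MeCN, 0 °C → rt
Reagents that add atoms: N-bromosuccinimide, O=C1CCC(=O)N1Br
Why: Electrophilic aromatic bromination goes para to an alkoxy group, and the 4-position is the only unhindered para site.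

Step 3
Reactants: 3 4-bromo-1,2-bis(methoxymethoxy)benzene; 4 methyl (R)-glycidate [methyl (2R)-oxirane-2-carboxylate]
Product: 6 methyl (2R)-3-[3,4-bis(methoxymethoxy)phenyl]-2-hydroxypropanoate, via arylmagnesium bromide 5 (not isolated)
Conditions: Mg turnings, THF, 40 °C; then CuI (10 mol%), 4 (0.8 eq), THF, −40 → −20 °C; then H2O
Reagents that add atoms: magnesium, [Mg] (stays only in intermediate 5)
Why: Grignard formation followed by CuI-catalysed SN2 epoxide opening at the unsubstituted CH2, which at −40 °C outruns addition to the ester; the (R) centre of 4 is not touched and becomes the (R) lactate centre.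

Step 4
Reactants: 6 methyl (2R)-3-[3,4-bis(methoxymethoxy)phenyl]-2-hydroxypropanoate; 7 acryloyl chloride
Product: 8 methyl (2R)-2-(acryloyloxy)-3-[3,4-bis(methoxymethoxy)phenyl]propanoate
Conditions: 7 (1.3 eq), Et3N (1.5 eq), CH2Cl2, −20 → 0 °C
Reagents that add atoms: none
Why: Acyl chloride esterification of the secondary alcohol; the cold, short amine exposure leaves the α-acyloxy ester centre (R) intact.

Step 5
Reactants: 3 4-bromo-1,2-bis(methoxymethoxy)benzene; 9 formaldehyde (used as dry paraformaldehyde)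
Product: 11 [3,4-bis(methoxymethoxy)phenyl]methanol, via 3,4-bis(methoxymethoxy)phenyllithium 10 (not isolated)
Conditions: n-BuLi (1.05 eq), THF, −78 °C, 30 min; then (CH2O)n (3 eq), −78 °C → rt; then H2O
Reagents that add atoms: n-butyllithium, [Li]CCCC (lithium stays only in intermediate 10)
Why: Bromine–lithium exchange is fast at −78 °C and leaves the MOM acetals alone, and addition of the aryllithium to formaldehyde (hydroxymethylation) gives the primary benzylic alcohol whose CH2 becomes C2 of the dihydrobenzofuran.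

Step 6
Reactants: 2 1,2-bis(methoxymethoxy)benzene; 12 dimethyl oxalate
Product: 14 methyl 2-[2,3-bis(methoxymethoxy)phenyl]-2-oxoacetate, via 2,3-bis(methoxymethoxy)phenyllithium 13 (not isolated)
Conditions: n-BuLi (1.1 eq), THF, 0 °C, 1 h; then cannulated into 12 (3 eq), THF, −78 °C; then H2O
Reagents that add atoms: n-butyllithium, [Li]CCCC (lithium stays only in intermediate 13)
Why: Directed ortho-metalation next to an OMOM group, then acylation by inverse addition to excess oxalate at −78 °C, which stops at the α-keto ester and sets the 1,2,3-substitution pattern of the central ring.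

Step 7
Reactants: 14 methyl 2-[2,3-bis(methoxymethoxy)phenyl]-2-oxoacetate
Product: 15 methyl 2-[2-hydroxy-3-(methoxymethoxy)phenyl]-2-oxoacetate
Conditions: MgBr2·OEt2 (3 eq), CH2Cl2/Et2O, 0 °C → rt; then H2O
Reagents that add atoms: none
Why: Chelation-controlled acetal cleavage: magnesium bridges the ketone oxygen and the flanked ortho acetal oxygen, and the ortho-acyl phenoxide is the better leaving group, so only the MOM group next to the keto ester is removed.

Step 8
Reactants: 15 methyl 2-[2-hydroxy-3-(methoxymethoxy)phenyl]-2-oxoacetate; 11 [3,4-bis(methoxymethoxy)phenyl]methanol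
Product: 16 methyl 2-[2-{[3,4-bis(methoxymethoxy)phenyl]methoxy}-3-(methoxymethoxy)phenyl]-2-oxoacetate
Conditions: PPh3 (1.3 eq), DIAD (1.3 eq), THF, 0 °C → rt
Reagents that add atoms: none
Why: Mitsunobu etherification of an acidic, hydrogen-bonded ortho-acyl phenol with a primary benzylic alcohol (SN2 at CH2); no stereocentre is involved.

Step 9
Reactants: 16 methyl 2-[2-{[3,4-bis(methoxymethoxy)phenyl]methoxy}-3-(methoxymethoxy)phenyl]-2-oxoacetate
Product: 17 N-tosylhydrazone of 16 (E/Z mixture at C=N), methyl 2-[2-{[3,4-bis(methoxymethoxy)phenyl]methoxy}-3-(methoxymethoxy)phenyl]-2-(2-tosylhydrazinylidene)acetate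
Conditions: TsNHNH2 (1.05 eq), MeOH, 50 °C
Reagents that add atoms: p-toluenesulfonyl hydrazide, Cc1ccc(S(=O)(=O)NN)cc1
Why: Condensation of the electrophilic α-keto ester carbonyl with the hydrazide needs no acid, so the MOM acetals are safe.

Step 10
Reactants: 17 N-tosylhydrazone of 16
Product: 19 methyl (2S,3S)-2-[3,4-bis(methoxymethoxy)phenyl]-7-(methoxymethoxy)-2,3-dihydro-1-benzofuran-3-carboxylate, via aryl diazoacetate 18 (not isolated)
Conditions: [Co(3,5-DitBu-ChenPhyrin)] (D2-symmetric chiral amidoporphyrin complex of divalent cobalt, 3 mol%; ligand antipode chosen for the 2S series), Cs2CO3 (2 eq), toluene, 40 °C, N2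
Reagents that add atoms: none
Why: Proposed new method: this is the key step; base releases diazo ester 18 (Bamford–Stevens); the divalent cobalt metalloradical takes it up with loss of N2 to give an α-(trivalent cobalt)-benzyl radical stabilised by the aryl and ester groups; this abstracts the weak α-oxy benzylic hydrogen of the neighbouring ArCH2–O group through a six-membered 1,5-HAT transition state; the resulting C2 radical attacks C3 in a 5-exo-tet radical substitution that forms the C2–C3 bond and returns divalent cobalt. The chiral amide pocket (N–H···O=C hydrogen bond to the ester) fixes the face of attack and so sets C2 as S, and the late ring-closing transition state places aryl and ester trans (3S). The closest known chemistry is cobalt metalloradical enantioselective intramolecular C–H alkylation with diazo compounds generated in situ from tosylhydrazones to give five-membered rings; the same ring is known from closed-shell dirhodium carbene C–H insertion.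

Step 11
Reactants: 19 methyl (2S,3S)-2-[3,4-bis(methoxymethoxy)phenyl]-7-(methoxymethoxy)-2,3-dihydro-1-benzofuran-3-carboxylate
Product: 20 (2S,3S)-2-[3,4-bis(methoxymethoxy)phenyl]-7-(methoxymethoxy)-2,3-dihydro-1-benzofuran-3-carboxylic acid
Conditions: Me3SnOH (5 eq), 1,2-dichloroethane, 80 °C; then cold 0.1 M HCl wash
Reagents that add atoms: trimethyltin hydroxide, C[Sn](C)(C)O
Why: Near-neutral Me3SnOH ester hydrolysis avoids enolisation and retro-oxa-Michael ring opening, so C2 and C3 keep their configuration.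

Step 12
Reactants: 20 (2S,3S)-2-[3,4-bis(methoxymethoxy)phenyl]-7-(methoxymethoxy)-2,3-dihydro-1-benzofuran-3-carboxylic acid; 8 methyl (2R)-2-(acryloyloxy)-3-[3,4-bis(methoxymethoxy)phenyl]propanoate
Product: 21 (2S,3S)-2-[3,4-bis(methoxymethoxy)phenyl]-4-[(1E)-3-{[(2R)-3-[3,4-bis(methoxymethoxy)phenyl]-1-methoxy-1-oxopropan-2-yl]oxy}-3-oxoprop-1-en-1-yl]-7-(methoxymethoxy)-2,3-dihydro-1-benzofuran-3-carboxylic acid
Conditions: Pd(OAc)2 (10 mol%), Ac-Ile-OH (20 mol%), KHCO3 (2 eq), 8 (1.5 eq), t-AmylOH, O2 (1 atm), 85 °C; then cold 0.5 M HCl to pH 3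
Reagents that add atoms: none
Why: Carboxylate-directed ortho C–H olefination by divalent palladium (Fujiwara–Moritani type with a mono-protected amino acid ligand, precedented on the methyl-ether analogue of this acid); C4 is the only ortho C–H, syn-insertion/β-hydride elimination gives the E alkene, and no stereocentre is touched.

Step 13
Reactants: 21 penta-MOM acid from step 12
Product: 22 (2S,3S)-2-(3,4-dihydroxyphenyl)-4-[(1E)-3-{[(2R)-3-(3,4-dihydroxyphenyl)-1-methoxy-1-oxopropan-2-yl]oxy}-3-oxoprop-1-en-1-yl]-7-hydroxy-2,3-dihydro-1-benzofuran-3-carboxylic acid (target)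
Conditions: 2 M HCl, THF/i-PrOH/H2O (5:4:1), 45 °C, Ar; preparative HPLC
Reagents that add atoms: none
Why: Acid-catalysed hydrolysis of the five aryl MOM acetals is much faster than hydrolysis of the methyl or cinnamate ester, methanol is avoided so the free acid is not esterified, and any reversible C2–O ionisation re-closes trans to the fixed C3 centre.

**Compound list**
1 | catechol (benzene-1,2-diol) | Oc1ccccc1O | starting material
2 | 1,2-bis(methoxymethoxy)benzene | COCOc1ccccc1OCOC | intermediate
3 | 4-bromo-1,2-bis(methoxymethoxy)benzene | COCOc1ccc(Br)cc1OCOC | intermediate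
4 | methyl (R)-glycidate [methyl (2R)-oxirane-2-carboxylate] | COC(=O)[C@H]1CO1 | starting material
5 | [3,4-bis(methoxymethoxy)phenyl]magnesium bromide | COCOc1ccc([Mg]Br)cc1OCOC | intermediate
6 | methyl (2R)-3-[3,4-bis(methoxymethoxy)phenyl]-2-hydroxypropanoate | COC(=O)[C@@H](Cc1ccc(OCOC)c(OCOC)c1)O | intermediate
7 | acryloyl chloride | C=CC(=O)Cl | starting material
8 | methyl (2R)-2-(acryloyloxy)-3-[3,4-bis(methoxymethoxy)phenyl]propanoate | COC(=O)[C@@H](Cc1ccc(OCOC)c(OCOC)c1)OC(=O)C=C | intermediate
9 | formaldehyde (as paraformaldehyde) | C=O | starting material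
10 | [3,4-bis(methoxymethoxy)phenyl]lithium | COCOc1ccc([Li])cc1OCOC | intermediate
11 | [3,4-bis(methoxymethoxy)phenyl]methanol | OCc1ccc(OCOC)c(OCOC)c1 | intermediate
12 | dimethyl oxalate | COC(=O)C(=O)OC | starting material
13 | [2,3-bis(methoxymethoxy)phenyl]lithium | COCOc1cccc([Li])c1OCOC | intermediate
14 | methyl 2-[2,3-bis(methoxymethoxy)phenyl]-2-oxoacetate | COC(=O)C(=O)c1cccc(OCOC)c1OCOC | intermediate
15 | methyl 2-[2-hydroxy-3-(methoxymethoxy)phenyl]-2-oxoacetate | COC(=O)C(=O)c1cccc(OCOC)c1O | intermediate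
16 | methyl 2-[2-{[3,4-bis(methoxymethoxy)phenyl]methoxy}-3-(methoxymethoxy)phenyl]-2-oxoacetate | COC(=O)C(=O)c1cccc(OCOC)c1OCc1ccc(OCOC)c(OCOC)c1 | intermediate
17 | N-tosylhydrazone of 16 (E/Z mixture) | COC(=O)C(=NNS(=O)(=O)c1ccc(C)cc1)c1cccc(OCOC)c1OCc1ccc(OCOC)c(OCOC)c1 | intermediate
18 | methyl 2-diazo-2-[2-{[3,4-bis(methoxymethoxy)phenyl]methoxy}-3-(methoxymethoxy)phenyl]acetate | COC(=O)C(=[N+]=[N-])c1cccc(OCOC)c1OCc1ccc(OCOC)c(OCOC)c1 | intermediate
19 | methyl (2S,3S)-2-[3,4-bis(methoxymethoxy)phenyl]-7-(methoxymethoxy)-2,3-dihydro-1-benzofuran-3-carboxylate (trans) | c1ccc(OCOC)c2c1[C@H](C(=O)OC)[C@@H](c1ccc(OCOC)c(OCOC)c1)O2 | intermediate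
20 | (2S,3S)-2-[3,4-bis(methoxymethoxy)phenyl]-7-(methoxymethoxy)-2,3-dihydro-1-benzofuran-3-carboxylic acid | c1ccc(OCOC)c2c1[C@H](C(=O)O)[C@@H](c1ccc(OCOC)c(OCOC)c1)O2 | intermediate
21 | (2S,3S)-2-[3,4-bis(methoxymethoxy)phenyl]-4-[(1E)-3-{[(2R)-3-[3,4-bis(methoxymethoxy)phenyl]-1-methoxy-1-oxopropan-2-yl]oxy}-3-oxoprop-1-en-1-yl]-7-(methoxymethoxy)-2,3-dihydro-1-benzofuran-3-carboxylic acid | COC(=O)[C@@H](Cc1ccc(OCOC)c(OCOC)c1)OC(=O)/C=C/c1ccc(OCOC)c2c1[C@H](C(=O)O)[C@@H](c1ccc(OCOC)c(OCOC)c1)O2 | intermediate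
22 | (2S,3S)-2-(3,4-dihydroxyphenyl)-4-[(1E)-3-{[(2R)-3-(3,4-dihydroxyphenyl)-1-methoxy-1-oxopropan-2-yl]oxy}-3-oxoprop-1-en-1-yl]-7-hydroxy-2,3-dihydro-1-benzofuran-3-carboxylic acid | COC(=O)[C@@H](Cc1ccc(O)c(O)c1)OC(=O)/C=C/c1ccc(O)c2c1[C@H](C(=O)O)[C@@H](c1ccc(O)c(O)c1)O2 | target

**Step count**
Total: 13 steps. Longest linear sequence: 9 steps (steps 1, 6, 7, 8, 9, 10, 11, 12, 13; the chain through steps 1, 2, 5, 8, 9, 10, 11, 12, 13 is equally long).

**Three steps most likely to fail, with fallbacks**

Step 10 (metalloradical C–H alkylation). Donor/acceptor diazo esters are slow to activate on cobalt porphyrins, so carbene dimerisation, a poor trans:cis ratio or low ee are all possible. The fallback sets out from 17 and comes back at 19. Hydrazone 17 is treated with DBU in CH2Cl2 at rt and the diazo ester 18 is isolated. It is then decomposed with the chiral dirhodium carboxylate Rh2(R-PTTL)4 (1 mol%, toluene, −60 °C; the enantiomeric catalyst if the sense is opposite). This is a closed-shell carbenoid C–H insertion, known to give cis-2-aryl-3-alkoxycarbonyl dihydrobenzofurans in high ee, and affords the cis ester methyl (2S,3R)-2-[3,4-bis(methoxymethoxy)phenyl]-7-(methoxymethoxy)-2,3-dihydro-1-benzofuran-3-carboxylate F1. Epimerisation at C3 with NaOMe in MeOH (0 °C → rt) gives the trans ester 19.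

Step 7 (selective removal of one MOM group). The Lewis acid may remove the wrong acetal or both. The fallback sets out from 1 and comes back at 15, bypassing steps 6 and 7. Catechol 1 is mono-protected (MOMCl 1.0 eq, i-Pr2NEt, CH2Cl2) to 2-(methoxymethoxy)phenol F2. Its bromomagnesium phenoxide (EtMgBr, toluene) reacts with methyl glyoxylate (COC(=O)C=O) in a chelation-directed, ortho-specific hydroxyalkylation to give methyl 2-hydroxy-2-[2-hydroxy-3-(methoxymethoxy)phenyl]acetate F3 (racemic). Activated MnO2 (CH2Cl2, rt) then oxidises the benzylic alcohol to keto ester 15.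

Step 13 (global deprotection). Aqueous acid with liberated formaldehyde may damage the catechols, open the benzylic C2–O bond or partly hydrolyse the esters. The fallback sets out from 21 and comes back at 22. TESOTf/2,2'-bipyridyl (CH2Cl2, 0 °C; aqueous work-up, which hydrolyses the silyl ester) exchanges all five aryl MOM ethers directly for triethylsilyl ethers, giving (2S,3S)-2-[3,4-bis(triethylsilyloxy)phenyl]-4-[(1E)-3-{[(2R)-3-[3,4-bis(triethylsilyloxy)phenyl]-1-methoxy-1-oxopropan-2-yl]oxy}-3-oxoprop-1-en-1-yl]-7-(triethylsilyloxy)-2,3-dihydro-1-benzofuran-3-carboxylic acid F4. HF·pyridine (THF/pyridine, 0 °C) then removes the silyl groups under near-neutral fluoride conditions to give 22.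

**Further compounds**
F1 | step 10 | methyl (2S,3R)-2-[3,4-bis(methoxymethoxy)phenyl]-7-(methoxymethoxy)-2,3-dihydro-1-benzofuran-3-carboxylate (cis) | c1ccc(OCOC)c2c1[C@@H](C(=O)OC)[C@@H](c1ccc(OCOC)c(OCOC)c1)O2
F2 | step 7 | 2-(methoxymethoxy)phenol | COCOc1ccccc1O
F3 | step 7 | methyl 2-hydroxy-2-[2-hydroxy-3-(methoxymethoxy)phenyl]acetate (racemic) | COC(=O)C(O)c1cccc(OCOC)c1O
F4 | step 13 | (2S,3S)-2-[3,4-bis(triethylsilyloxy)phenyl]-4-[(1E)-3-{[(2R)-3-[3,4-bis(triethylsilyloxy)phenyl]-1-methoxy-1-oxopropan-2-yl]oxy}-3-oxoprop-1-en-1-yl]-7-(triethylsilyloxy)-2,3-dihydro-1-benzofuran-3-carboxylic acid | COC(=O)[C@@H](Cc1ccc(O[Si](CC)(CC)CC)c(O[Si](CC)(CC)CC)c1)OC(=O)/C=C/c1ccc(O[Si](CC)(CC)CC)c2c1[C@H](C(=O)O)[C@@H](c1ccc(O[Si](CC)(CC)CC)c(O[Si](CC)(CC)CC)c1)O2
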